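(The runs are simulated for substances that don't exist; scatter was added.)

A small charge of solid substrate, 0.020 M in larch, is followed here on its way to ring; alder ran earlier with 0.030 M.

| flask | solid substrate | remark | time |
|---|---|---|---|
| larch | 0.020 M | the very flask that is asked about, followed so far |  |
| alder | 0.030 M | run made earlier |  |
| flask | 0.020 M |  | 3.0 h |

- larch (time / min: ring / %, solid substrate / %): 50.0: 5.9, 93.5; 60.0: 7.4, 91.7; 80.0: 9.9, 89.0
- alder (time / h: ring / %, solid substrate / %): 0.833: 4.0, 95.7; 1.00: 4.8, 94.7; 1.50: 7.5, 91.8; 2.00: 10.3, 89.9; 3.00: 14.7, 83.8

(readings scatter by 0.3 percentage points)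

- time up to 3.0 h at which ring stands highest
- the amount of ring, in percent of the solid substrate charged, at that time
- the first time at which ring reaches 16%, in the same percent

I read the ring columns against each other. Larch reaches 9.9% at 80.0 min and alder reaches 14.7% at 3.00 h, so in percent per hour the smaller charge looks faster. Percent misleads here, so the thing to watch is [ring] itself. The last larch reading gives [ring] over time of 1.49 mM/h, and the last alder reading gives 1.47 mM/h, nearly the same. I call this mean rate of [ring], reached concentration divided by elapsed time, the feed, a zero-order rate. The first alder reading gives 1.44 mM/h, so across the alder readings replacing the curve by its mean costs little.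

For larch at 3.0 h the feed gives 4.41 mM, or 22.1% of the charge, and alder has already reached that [ring]. This is less than the charge, so by my reckoning solid substrate remains and ring still climbs, and I put its highest at 3.0 h. The asked level is 3.20 mM, which the feed reaches at 2.18 h.

The forecast gives 22% at 3 h and the level at 2.17 h, holding that “The rate is therefore independent of the amount of solid”.

The flask gives 23.0% at 3.00 h and reaches the level at 2.13 h.

    starting material → ring (k = 0.00230 /s)
    2 starting material → open dimer (k = 0.0580 /M/s)
    solid substrate ⇌ starting material, rate k3*(cs3 - [starting material]) while solid is left; crystals form when [starting material] > cs3 (solubility = 9.70 mM, k = 4.70 × 10⁻⁵ /s)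

In this flask starting material is made as fast as it is used up, the ratio being 1.00 at 1.50 h and 1.00 at 3.00 h. It stands at 0.962% at 1.50 h and 0.962% at 3.00 h, while ring goes from 11.0% to 23.0%. The mean of this flask over 3.0 h is 1.53 mM/h, a little above my feed. In the neighbour flask with 0.0080 M of solid substrate the feed gives 55.1% at 3.0 h, and ring stands at 57.4%.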